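## Structural features

The target is an achiral dihydrochalcone (C26H32O6): two benzene rings joined by an aryl ketone carbon and two methylene groups. C2 of the heterocycle carries two methyl groups, so there is no stereocentre and no pair of adjacent stereocentres to relate. Ring A is a phloroglucinol nucleus. Its acyl-bearing carbon (C6, chroman numbering) lies between two free hydroxyls (C5–OH, C7–OH), and the third oxygen is O1 of a fused 2,2-dimethyl-3,4-dihydro-2H-pyran (O1, C2, C3, C4, C4a, C8a). O1 is therefore para to the ketone and C8 is the only aromatic C–H of ring A. Ring B carries the side chain at C1, a free hydroxyl at C3, a methoxy at C4 and a prenyl group at C5. This is the isovanillin pattern (methoxy para to the chain), not the vanillin pattern. The fragile groups are the trisubstituted alkene of the ring B prenyl (acid, electrophiles, hydrogenation catalysts), the electron-rich ring A with its nucleophilic C8–H, and the free phenols. The real difficulty is selectivity, not bond construction: one of three phloroglucinol oxygens must become the pyran oxygen while the two flanking the ketone stay free, and one of two prenyl groups must cyclise while the other survives. The key step uses the fact that C4a–C4–C3–C2(CH3)2 is a prenyl group folded onto O1, so opening O1–C2 reveals a ring A C-prenyl phenol whose hydroxyl para to the ketone can trap the tertiary cation.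

## Logic of the disconnections

**18 ⇒ 17.** The three O–CH2 bonds of allyl ethers (O5 and O7 of ring A, O3 of ring B) are cut. Allyl is chosen because it withstands base, hydride and the protic acid of the key step, yet leaves under neutral palladium catalysis that does not touch a trisubstituted alkene. The gain is that 17 hides all three phenols that would otherwise interfere. The forward step must not C-allylate the electron-rich C8 position, so an amine allyl acceptor is used in excess.

**17 ⇒ 16.** The O1–C2 bond is cut, opening the dihydropyran to a ring A prenyl group next to a free hydroxyl para to the ketone. This removes the only ring that has to be built. The forward step needs the correct oxygen to close and the ring B prenyl to survive. Hydrogen bonding of the ortho hydroxyls to the ketone would not secure this: only one of them can be chelated at a time, and even a chelated hydroxyl closes onto a neighbouring prenyl cation, so linear and angular chromans would both form. In 16 both oxygens ortho to the ketone are therefore allyl ethers and the para hydroxyl is the only free one on ring A.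

**16 ⇒ 14 (through 15).** The aryl–CH2 bond of the ring A prenyl group is exchanged for the O4′–C(CH3)2 bond of a 1,1-dimethylallyl ether. A [3,3] shift places the prenyl group and frees the para hydroxyl in one neutral step. Because O2′ and O6′ carry identical groups, the two ortho carbons are equivalent and no regiochemical question arises. This replaces a late base-mediated C-prenylation of an acylphloroglucinol, which would give C-mono, C-di and O-prenyl mixtures and would also alkylate a free ring B phenol. The forward step must outrun heterolysis of the tertiary ether and must run below the temperature at which simple allyl aryl ethers rearrange.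

**14 ⇒ 12 ⇒ 10 + 6 (through 13 and 11).** The Cα–Cβ single bond is traced back to the enone, and the Cα=Cβ bond is then cut by a retro-aldol condensation. This divides the molecule into a ring A methyl ketone and a ring B aldehyde of similar size. The forward reduction must be a conjugate hydride delivery, because hydrogenation would not distinguish the enone from three allyl ethers, a 1,1-dimethylallyl ether and a prenyl group.

**10 ⇒ 9 ⇒ 8 ⇒ 7.** The two ortho O–allyl bonds are cut, the vinyl group is traced to an ethynyl group, and the O4–C(CH3)2 bond is cut. This leads to a commercial trihydroxy ketone. The forward etherification must pick the most acidic, unchelated para hydroxyl, and the semi-hydrogenation must stop at the alkene.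

**6 ⇒ 5 ⇒ 3 + 4.** The ring B O–allyl bond and then the aryl–CH2 bond of the ring B prenyl group are cut, giving an aryl bromide and a prenyl metal reagent. The coupling must join the less substituted allyl terminus and tolerate a free phenol and an aldehyde. It is placed before the allylation so that zerovalent palladium never meets an aryl allyl ether at high temperature.

**3 ⇒ 2 ⇒ 1.** The two O–CH3 bonds are exchanged. In 1 the free hydroxyl is para to the aldehyde and the methoxy is meta, the reverse of what ring B needs. The methyl is therefore removed and put back on the other oxygen. The remethylation must select the more acidic hydroxyl para to the aldehyde.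

## Other disconnections considered

**Alternative 1:** The cut is the C4a–C4 aryl–carbon bond of a chromene. In the forward direction a cationic phosphine–gold catalyst such as Ph3PAuNTf2 (monovalent gold) activates the terminal alkyne of the symmetric ether A1 (4-[(2-methylbut-3-yn-2-yl)oxy]-2,6-bis(methoxymethoxy)benzaldehyde), and the ortho carbon closes in a 6-endo-dig hydroarylation to chromene aldehyde A2.
- *In favour:* A1 has a mirror plane through the aldehyde and the ether oxygen, so both ortho carbons are the same and regiochemistry cannot fail. On this point it equals the masked precursor 16 and needs no extra protecting groups to achieve it. No second prenyl group is present when the ring forms, so on chemoselectivity it is better than the chosen plan. The catalysis is mild.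
- *Against:* The ring arrives one oxidation level too high, and the C3–C4 alkene must be hydrogenated before ring B with its own alkene is attached. The product is an aldehyde, so the whole C3 bridge still has to be built (methyl addition and oxidation, then aldol and conjugate reduction, or an equivalent). The methoxymethyl ethers must finally be removed with acid in the presence of the ring B prenyl group.
- *Comparison:* Preparing A1 needs the same para-selective etherification of a trioxygenated aryl carbonyl compound as step 5, so that risk is equal. In step count it is equal at best and probably one or two steps longer.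

**Alternative 2:** The cut removes three bonds of ring A (C4a–C8a, C5–C6, C8–C8a). In the forward direction heating cyclobutenone A4 (3-ethoxycyclobut-2-en-1-one) with siloxyalkyne A3 (triisopropyl[(5-methylhex-4-en-1-yn-1-yl)oxy]silane) would give phenol A5 (5-ethoxy-2-prenyl-3-[(triisopropylsilyl)oxy]phenol) through vinylketene formation, [2+2] cycloaddition, ring opening and 6π electrocyclisation.
- *In favour:* The three oxygens are born different (free hydroxyl, silyl ether, ethyl ether) and the prenyl group is fixed between the free hydroxyl and the silyl ether. Closure of the pyran onto the single free hydroxyl would be unambiguous, which equals the chosen plan on regiocontrol. The cascade needs no metal.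
- *Against:* Ring A is a cheap commercial aromatic, and building it from A3 and A4 (both needing their own syntheses) costs many steps. The ethyl ether ends up ortho to the ketone and would need a boron trihalide-type cleavage that threatens the ring B prenyl and methoxy groups. The later acylation must go between the silyloxy and ethoxy groups and not to the freer position next to the pyran oxygen, which nothing in A5 ensures.
- *Comparison:* Mechanistically attractive and equal on oxygen differentiation, but clearly longer and weaker in the endgame.

**Alternative 3:** The cut is the O1–C8a aryl–oxygen bond. In the forward direction Pd(OAc)2 with a bulky biarylphosphine and Cs2CO3 would insert into the triflate of A6 (4-formyl-2-(3-hydroxy-3-methylbutyl)-3,5-bis(methoxymethoxy)phenyl trifluoromethanesulfonate) and couple the tertiary alkoxide to give chroman aldehyde A7.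
- *In favour:* The position of the triflate dictates the site of closure, so regiocontrol equals the chosen plan. No carbocation is involved, so on chemoselectivity towards alkenes it is better in principle. The tertiary alkoxide has no β-hydrogen on the carbinol carbon, and the saturated ring is formed directly, unlike in alternative 1 (A7 is the dihydro form of A2).
- *Against:* A6 needs the same differentiation of three oxygens plus a hydroxyalkyl chain and an aldehyde, so the selectivity problem is moved earlier, not removed. The electron-rich, ortho-substituted triflate is slow in oxidative addition and open to hydrolysis by carbonate. C–O reductive elimination with a hindered alkoxide is the difficult step. The aldehyde then needs the same elaboration and final acidic deprotection as in alternative 1.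
- *Comparison:* Longer than the chosen plan.

Key step: step 11

Remarks on the chemistry: ring A of open-chain compounds is numbered with primes from the acyl-bearing carbon C1′, and ring-closed compounds use chroman numbering. 5-Bromovanillin has its methyl group on the wrong oxygen for ring B, so steps 1 and 2 move it. 2,4,6-Trihydroxyacetophenone is assumed to be used dried.

## Route

Step 1
Reactants: 1 5-bromovanillin (3-bromo-4-hydroxy-5-methoxybenzaldehyde)
Product: 2 3-bromo-4,5-dihydroxybenzaldehyde
Conditions: AlCl3, pyridine, CH2Cl2, reflux; then aq. HCl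
Reagents that add atoms: none
Why: Lewis-acid demethylation of an ortho-hydroxy aryl methyl ether: the aluminium chelate of the phenoxide and the neighbouring methoxy oxygen activates the O–CH3 bond and pyridine removes the methyl group by SN2 attack; the aldehyde and the aryl bromide are inert.

Step 2
Reactants: 2 3-bromo-4,5-dihydroxybenzaldehyde
Product: 3 3-bromo-5-hydroxy-4-methoxybenzaldehyde
Conditions: MeI (1 equiv), DBU (1 equiv), DMF, 0 °C → rt
Reagents that add atoms: iodomethane, CI
Why: Regioselective Williamson mono-methylation: the hydroxyl para to the aldehyde and ortho to bromine is the more acidic, so one equivalent of base should give mainly its phenoxide, which is methylated to the isovanillin pattern needed for ring B.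

Step 3
Reactants: 3 3-bromo-5-hydroxy-4-methoxybenzaldehyde; 4 tributyl(3-methylbut-2-en-1-yl)stannane
Product: 5 3-hydroxy-4-methoxy-5-(3-methylbut-2-en-1-yl)benzaldehyde
Conditions: Pd(PPh3)4 (cat.), DMF, 95 °C
Reagents that add atoms: none
Why: Stille coupling of an aryl bromide with a prenylstannane under zerovalent palladium; reductive elimination at the less hindered allyl terminus should give the linear prenyl arene, and the free phenol and the aldehyde are tolerated.

Step 4
Reactants: 5 3-hydroxy-4-methoxy-5-(3-methylbut-2-en-1-yl)benzaldehyde
Product: 6 3-(allyloxy)-4-methoxy-5-(3-methylbut-2-en-1-yl)benzaldehyde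
Conditions: allyl bromide, K2CO3, DMF, rt
Reagents that add atoms: allyl bromide, C=CCBr
Why: Williamson etherification of the only phenol; the allyl ether keeps acidic O–H away from the aldol and copper hydride steps and is removed with the ring A allyl groups at the end.

Step 5
Reactants: 7 2,4,6-trihydroxyacetophenone
Product: 8 1-[2,6-dihydroxy-4-[(2-methylbut-3-yn-2-yl)oxy]phenyl]ethan-1-one
Conditions: 3-chloro-3-methylbut-1-yne, DBU (1.1 equiv), CuCl2·2H2O (cat.), MeCN, 0 °C
Reagents that add atoms: 3-chloro-3-methylbut-1-yne, CC(C)(Cl)C#C
Why: Copper-catalysed propargylic etherification of a phenol; with about one equivalent of base only the most acidic, unchelated hydroxyl para to the ketone is deprotonated, and its oxygen attacks the tertiary propargylic carbon of the copper-activated electrophile.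

Step 6
Reactants: 8 1-[2,6-dihydroxy-4-[(2-methylbut-3-yn-2-yl)oxy]phenyl]ethan-1-one
Product: 9 1-[2,6-dihydroxy-4-[(2-methylbut-3-en-2-yl)oxy]phenyl]ethan-1-one
Conditions: H2 (1 atm), Pd/CaCO3 poisoned with Pb(OAc)2 (Lindlar catalyst), quinoline, EtOAc, rt
Reagents that add atoms: none
Why: Lindlar semi-hydrogenation of the terminal alkyne to the vinyl group; the poisoned catalyst should stop at the alkene and leave the aryl ketone alone, and no other alkene is present yet.

Step 7
Reactants: 9 1-[2,6-dihydroxy-4-[(2-methylbut-3-en-2-yl)oxy]phenyl]ethan-1-one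
Product: 10 1-[2,6-bis(allyloxy)-4-[(2-methylbut-3-en-2-yl)oxy]phenyl]ethan-1-one
Conditions: allyl bromide (excess), Cs2CO3, DMF, rt
Reagents that add atoms: allyl bromide, C=CCBr
Why: Double Williamson etherification of the two hydroxyls ortho to the ketone; caesium carbonate in DMF alkylates chelated phenols at room temperature, which keeps the tertiary allyl ether below its rearrangement temperature.

Step 8
Reactants: 10 1-[2,6-bis(allyloxy)-4-[(2-methylbut-3-en-2-yl)oxy]phenyl]ethan-1-one; 6 3-(allyloxy)-4-methoxy-5-(3-methylbut-2-en-1-yl)benzaldehyde
Product: 12 (E)-1-[2,6-bis(allyloxy)-4-[(2-methylbut-3-en-2-yl)oxy]phenyl]-3-[3-(allyloxy)-4-methoxy-5-(3-methylbut-2-en-1-yl)phenyl]prop-2-en-1-one, via aldol adduct 11 (not isolated)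
Conditions: KOH, EtOH/H2O, rt
Reagents that add atoms: none
Why: Claisen–Schmidt condensation of a methyl ketone with a non-enolisable aldehyde; the β-hydroxy ketone dehydrates by E1cB to the thermodynamically favoured E-enone, and neither partner has a free phenol to slow the reaction or cyclise to a flavanone.

Step 9
Reactants: 12 (E)-1-[2,6-bis(allyloxy)-4-[(2-methylbut-3-en-2-yl)oxy]phenyl]-3-[3-(allyloxy)-4-methoxy-5-(3-methylbut-2-en-1-yl)phenyl]prop-2-en-1-one
Product: 14 1-[2,6-bis(allyloxy)-4-[(2-methylbut-3-en-2-yl)oxy]phenyl]-3-[3-(allyloxy)-4-methoxy-5-(3-methylbut-2-en-1-yl)phenyl]propan-1-one, via silyl enol ether 13 (not isolated)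
Conditions: [(Ph3P)CuH]6 (cat.), PhMe2SiH, toluene, rt; then K2CO3, MeOH
Reagents that add atoms: none
Why: Copper hydride-catalysed conjugate reduction: the phosphine copper hydride adds hydride only to the β-carbon of the enone, the copper enolate is silylated by the silane, and methanolysis releases the ketone; unactivated alkenes (allyl, 1,1-dimethylallyl, prenyl) are not touched, and the enol silane protects the carbonyl from further reduction.

Step 10
Reactants: 14 1-[2,6-bis(allyloxy)-4-[(2-methylbut-3-en-2-yl)oxy]phenyl]-3-[3-(allyloxy)-4-methoxy-5-(3-methylbut-2-en-1-yl)phenyl]propan-1-one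
Product: 16 1-[2,6-bis(allyloxy)-4-hydroxy-3-(3-methylbut-2-en-1-yl)phenyl]-3-[3-(allyloxy)-4-methoxy-5-(3-methylbut-2-en-1-yl)phenyl]propan-1-one, via cyclohexadienone 15 (not isolated)
Conditions: PhNEt2, 125 °C
Reagents that add atoms: none
Why: Aromatic Claisen rearrangement of a 1,1-dimethylallyl aryl ether: the [3,3] shift inverts the allyl unit, so the normal prenyl group arrives at the carbon ortho to O4′ and the dienone tautomerises to the free para phenol. Both ortho carbons are equivalent, and the primary allyl ethers need far higher temperatures to rearrange.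

Step 11
Reactants: 16 1-[2,6-bis(allyloxy)-4-hydroxy-3-(3-methylbut-2-en-1-yl)phenyl]-3-[3-(allyloxy)-4-methoxy-5-(3-methylbut-2-en-1-yl)phenyl]propan-1-one
Product: 17 1-[5,7-bis(allyloxy)-2,2-dimethyl-3,4-dihydro-2H-chromen-6-yl]-3-[3-(allyloxy)-4-methoxy-5-(3-methylbut-2-en-1-yl)phenyl]propan-1-one
Conditions: p-TsOH·H2O (cat.), toluene (dilute), 60 °C
Reagents that add atoms: none
Why: The acid protonates the ring A prenyl alkene at C3 (Markovnikov) to give a tertiary cation at C2, which the only free ring A hydroxyl, O4′ para to the ketone, captures before losing its proton; this forms O1–C2 and closes the dihydropyran. The closest known reaction type is the acid-catalysed cyclisation of ortho-prenylphenols to 2,2-dimethylchromans, an intramolecular Markovnikov hydroalkoxylation. The ring closes in the 6-endo-trig mode, with both former alkene carbons inside the ring. No stereocentre is formed because C2 carries two methyl groups. The choice of oxygen is secured by the substrate and not by hydrogen bonding: O2′ and O6′ are allyl ethers, so the oxygen that is ortho to the ketone and also flanks the prenyl group could close only by expelling an allyl cation, which is far slower than loss of a proton. The choice between the two prenyl groups rests on the ring B prenyl having only a methoxy group and a C–H as neighbours and an allylated phenol, so in non-nucleophilic toluene its cation has nothing to add and returns to the alkene by proton loss. The three allyl ethers are monosubstituted alkenes and protonate much more slowly than a trisubstituted one. Catalytic sulfonic acid, dilution and moderate temperature limit intermolecular alkylation of the electron-rich ring A.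

Step 12
Reactants: 17 1-[5,7-bis(allyloxy)-2,2-dimethyl-3,4-dihydro-2H-chromen-6-yl]-3-[3-(allyloxy)-4-methoxy-5-(3-methylbut-2-en-1-yl)phenyl]propan-1-one
Product: 18 1-(5,7-dihydroxy-2,2-dimethyl-3,4-dihydro-2H-chromen-6-yl)-3-[3-hydroxy-4-methoxy-5-(3-methylbut-2-en-1-yl)phenyl]propan-1-one (CNP0408176.0)
Conditions: Pd(PPh3)4 (cat.), morpholine (excess), THF, rt → 40 °C
Reagents that add atoms: none
Why: Tsuji–Trost-type deallylation: zerovalent palladium ionises each aryl allyl ether to a π-allyl complex and a phenoxide, and morpholine takes the allyl group irreversibly; the prenyl alkene has no leaving group and the chroman ether is inert, so the three phenols are freed under neutral conditions.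

## Compound list

1 | 5-bromovanillin (3-bromo-4-hydroxy-5-methoxybenzaldehyde) | COc1cc(C=O)cc(Br)c1O | starting material
2 | 3-bromo-4,5-dihydroxybenzaldehyde | O=Cc1cc(O)c(O)c(Br)c1 | intermediate
3 | 3-bromo-5-hydroxy-4-methoxybenzaldehyde | COc1c(O)cc(C=O)cc1Br | intermediate
4 | tributyl(3-methylbut-2-en-1-yl)stannane | CCCC[Sn](CCCC)(CCCC)CC=C(C)C | starting material
5 | 3-hydroxy-4-methoxy-5-(3-methylbut-2-en-1-yl)benzaldehyde | COc1c(O)cc(C=O)cc1CC=C(C)C | intermediate
6 | 3-(allyloxy)-4-methoxy-5-(3-methylbut-2-en-1-yl)benzaldehyde | COc1c(OCC=C)cc(C=O)cc1CC=C(C)C | intermediate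
7 | 2,4,6-trihydroxyacetophenone | CC(=O)c1c(O)cc(O)cc1O | starting material
8 | 1-[2,6-dihydroxy-4-[(2-methylbut-3-yn-2-yl)oxy]phenyl]ethan-1-one | CC(=O)c1c(O)cc(OC(C)(C)C#C)cc1O | intermediate
9 | 1-[2,6-dihydroxy-4-[(2-methylbut-3-en-2-yl)oxy]phenyl]ethan-1-one | CC(=O)c1c(O)cc(OC(C)(C)C=C)cc1O | intermediate
10 | 1-[2,6-bis(allyloxy)-4-[(2-methylbut-3-en-2-yl)oxy]phenyl]ethan-1-one | CC(=O)c1c(OCC=C)cc(OC(C)(C)C=C)cc1OCC=C | intermediate
11 | aldol adduct, racemic: 1-[2,6-bis(allyloxy)-4-[(2-methylbut-3-en-2-yl)oxy]phenyl]-3-[3-(allyloxy)-4-methoxy-5-(3-methylbut-2-en-1-yl)phenyl]-3-hydroxypropan-1-one | C=CCOc1cc(OC(C)(C)C=C)cc(OCC=C)c1C(=O)CC(O)c1cc(OCC=C)c(OC)c(CC=C(C)C)c1 | intermediate (not isolated)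
12 | (E)-1-[2,6-bis(allyloxy)-4-[(2-methylbut-3-en-2-yl)oxy]phenyl]-3-[3-(allyloxy)-4-methoxy-5-(3-methylbut-2-en-1-yl)phenyl]prop-2-en-1-one | C=CCOc1cc(OC(C)(C)C=C)cc(OCC=C)c1C(=O)/C=C/c1cc(OCC=C)c(OC)c(CC=C(C)C)c1 | intermediate
13 | dimethyl(phenyl)silyl enol ether of 14 (enol ether geometry not defined) | C=CCOc1cc(OC(C)(C)C=C)cc(OCC=C)c1C(O[Si](C)(C)c2ccccc2)=CCc3cc(OCC=C)c(OC)c(CC=C(C)C)c3 | intermediate (not isolated)
14 | 1-[2,6-bis(allyloxy)-4-[(2-methylbut-3-en-2-yl)oxy]phenyl]-3-[3-(allyloxy)-4-methoxy-5-(3-methylbut-2-en-1-yl)phenyl]propan-1-one | C=CCOc1cc(OC(C)(C)C=C)cc(OCC=C)c1C(=O)CCc1cc(OCC=C)c(OC)c(CC=C(C)C)c1 | intermediate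
15 | cyclohexadienone tautomer of 16, racemic: 3,5-bis(allyloxy)-4-[3-[3-(allyloxy)-4-methoxy-5-(3-methylbut-2-en-1-yl)phenyl]propanoyl]-6-(3-methylbut-2-en-1-yl)cyclohexa-2,4-dien-1-one | C=CCOC1=CC(=O)C(CC=C(C)C)C(OCC=C)=C1C(=O)CCc1cc(OCC=C)c(OC)c(CC=C(C)C)c1 | intermediate (not isolated)
16 | 1-[2,6-bis(allyloxy)-4-hydroxy-3-(3-methylbut-2-en-1-yl)phenyl]-3-[3-(allyloxy)-4-methoxy-5-(3-methylbut-2-en-1-yl)phenyl]propan-1-one | C=CCOc1cc(O)c(CC=C(C)C)c(OCC=C)c1C(=O)CCc1cc(OCC=C)c(OC)c(CC=C(C)C)c1 | intermediate
17 | 1-[5,7-bis(allyloxy)-2,2-dimethyl-3,4-dihydro-2H-chromen-6-yl]-3-[3-(allyloxy)-4-methoxy-5-(3-methylbut-2-en-1-yl)phenyl]propan-1-one | C=CCOc1cc2OC(C)(C)CCc2c(OCC=C)c1C(=O)CCc1cc(OCC=C)c(OC)c(CC=C(C)C)c1 | intermediate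
18 | 1-(5,7-dihydroxy-2,2-dimethyl-3,4-dihydro-2H-chromen-6-yl)-3-[3-hydroxy-4-methoxy-5-(3-methylbut-2-en-1-yl)phenyl]propan-1-one | COc1c(O)cc(CCC(=O)c2c(O)cc3c(c2O)CCC(C)(C)O3)cc1CC=C(C)C | target

## Step count and least certain steps

Total step count: 12. Longest linear sequence: 9 steps (steps 1–4, then 8–12); the ring A branch (steps 5–7) joins at step 8.

**Step 11 (key step).** The most likely failure is acid chemistry at the ring B prenyl alkene running beside the wanted closure. That alkene protonates about as readily as the ring A one. Its cation has no oxygen to close onto, but on prolonged exposure it may lose a proton to the terminal alkene isomer, alkylate C6 of ring B to an indane, or alkylate the electron-rich ring A of another molecule. The fallback moves the closure ahead of the fragment union, so that no second prenyl group is present. It sets out from 10 and returns at 17.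
- Heating 10 in PhNEt2 should give, by the same Claisen shift, 1-[2,6-bis(allyloxy)-4-hydroxy-3-(3-methylbut-2-en-1-yl)phenyl]ethan-1-one F1.
- Catalytic p-TsOH in toluene should close F1 to 1-[5,7-bis(allyloxy)-2,2-dimethyl-3,4-dihydro-2H-chromen-6-yl]ethan-1-one F2.
- Claisen–Schmidt condensation of F2 with 6 (KOH, EtOH) should give the chroman chalcone (E)-1-[5,7-bis(allyloxy)-2,2-dimethyl-3,4-dihydro-2H-chromen-6-yl]-3-[3-(allyloxy)-4-methoxy-5-(3-methylbut-2-en-1-yl)phenyl]prop-2-en-1-one F3.
- Copper hydride conjugate reduction of F3 as in step 9 then gives 17.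

**Step 5.** The most likely failure is loss of site selectivity in the etherification: C-alkylation of the phloroglucinol nucleus by the propargylic electrophile, or a second alkylation at an ortho hydroxyl, because the mono-anion is an ambident nucleophile and the electrophile is hindered. The fallback separates site selection from the difficult tertiary ether formation by using protecting groups. It sets out from 7 and returns at 10.
- MOMCl (1 equiv) and i-Pr2NEt should protect the para hydroxyl as 1-[2,6-dihydroxy-4-(methoxymethoxy)phenyl]ethan-1-one F4.
- Allyl bromide and Cs2CO3 give 1-[2,6-bis(allyloxy)-4-(methoxymethoxy)phenyl]ethan-1-one F5.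
- HCl in MeOH frees the single phenol of 1-[2,6-bis(allyloxy)-4-hydroxyphenyl]ethan-1-one F6.
- The copper-catalysed propargylation of step 5 on F6 gives 1-[2,6-bis(allyloxy)-4-[(2-methylbut-3-yn-2-yl)oxy]phenyl]ethan-1-one F7.
- Lindlar semi-hydrogenation of F7 leads to 10.

**Step 10.** The most likely failure is heterolysis of the tertiary allyl aryl ether outrunning the [3,3] shift. The phenoxide para to a ketone is a good leaving group, so loss of isoprene to the de-prenylated phenol may compete, as may crossover of the allyl cation. The fallback avoids a tertiary ether by using a para-Claisen–Cope shift of a primary prenyl ether. It sets out from 7 (through F4) and returns at 17.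
- F4 is O-prenylated at one ortho hydroxyl (prenyl bromide, K2CO3, acetone) to 1-[2-hydroxy-4-(methoxymethoxy)-6-[(3-methylbut-2-en-1-yl)oxy]phenyl]ethan-1-one F8.
- Heating F8 in PhNEt2 at about 200 °C should move the prenyl group by Claisen then Cope shifts to the carbon para to that oxygen, giving 1-[2,6-dihydroxy-4-(methoxymethoxy)-3-(3-methylbut-2-en-1-yl)phenyl]ethan-1-one F9.
- Double allylation gives 1-[2,6-bis(allyloxy)-4-(methoxymethoxy)-3-(3-methylbut-2-en-1-yl)phenyl]ethan-1-one F10.
- HCl in MeOH removes the methoxymethyl group of F10 to give F1, which continues through F2 and F3 to 17 as described for step 11.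

**Step 3.** The most likely failure is allylic transposition during transmetalation or reductive elimination, giving the 1,1-dimethylallyl isomer, or palladium-mediated transfer of the prenyl group to the aldehyde. The fallback replaces cross-coupling with a masked aldehyde and an aryl copper reagent. It sets out from 3 and returns at 6.
- Allylation of 3 gives 3-(allyloxy)-5-bromo-4-methoxybenzaldehyde F11.
- HC(OMe)3 in MeOH with catalytic acid gives the dimethyl acetal 1-(allyloxy)-3-bromo-5-(dimethoxymethyl)-2-methoxybenzene F12.
- Bromine–lithium exchange on F12 (n-BuLi, THF, −78 °C), transmetalation with CuBr·SMe2 and alkylation with prenyl bromide should give 1-(allyloxy)-5-(dimethoxymethyl)-2-methoxy-3-(3-methylbut-2-en-1-yl)benzene F13.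
- Dilute aqueous acid hydrolyses F13 to 6.

## Further compounds

F1 | step 11 | 1-[2,6-bis(allyloxy)-4-hydroxy-3-(3-methylbut-2-en-1-yl)phenyl]ethan-1-one | CC(=O)c1c(OCC=C)cc(O)c(CC=C(C)C)c1OCC=C
F2 | step 11 | 1-[5,7-bis(allyloxy)-2,2-dimethyl-3,4-dihydro-2H-chromen-6-yl]ethan-1-one | CC(=O)c1c(OCC=C)cc2OC(C)(C)CCc2c1OCC=C
F3 | step 11 | (E)-1-[5,7-bis(allyloxy)-2,2-dimethyl-3,4-dihydro-2H-chromen-6-yl]-3-[3-(allyloxy)-4-methoxy-5-(3-methylbut-2-en-1-yl)phenyl]prop-2-en-1-one | C=CCOc1cc2OC(C)(C)CCc2c(OCC=C)c1C(=O)/C=C/c1cc(OCC=C)c(OC)c(CC=C(C)C)c1
F4 | step 5 | 1-[2,6-dihydroxy-4-(methoxymethoxy)phenyl]ethan-1-one | CC(=O)c1c(O)cc(OCOC)cc1O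
F5 | step 5 | 1-[2,6-bis(allyloxy)-4-(methoxymethoxy)phenyl]ethan-1-one | CC(=O)c1c(OCC=C)cc(OCOC)cc1OCC=C
F6 | step 5 | 1-[2,6-bis(allyloxy)-4-hydroxyphenyl]ethan-1-one | CC(=O)c1c(OCC=C)cc(O)cc1OCC=C
F7 | step 5 | 1-[2,6-bis(allyloxy)-4-[(2-methylbut-3-yn-2-yl)oxy]phenyl]ethan-1-one | CC(=O)c1c(OCC=C)cc(OC(C)(C)C#C)cc1OCC=C
F8 | step 10 | 1-[2-hydroxy-4-(methoxymethoxy)-6-[(3-methylbut-2-en-1-yl)oxy]phenyl]ethan-1-one | CC(=O)c1c(O)cc(OCOC)cc1OCC=C(C)C
F9 | step 10 | 1-[2,6-dihydroxy-4-(methoxymethoxy)-3-(3-methylbut-2-en-1-yl)phenyl]ethan-1-one | CC(=O)c1c(O)cc(OCOC)c(CC=C(C)C)c1O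
F10 | step 10 | 1-[2,6-bis(allyloxy)-4-(methoxymethoxy)-3-(3-methylbut-2-en-1-yl)phenyl]ethan-1-one | CC(=O)c1c(OCC=C)cc(OCOC)c(CC=C(C)C)c1OCC=C
F11 | step 3 | 3-(allyloxy)-5-bromo-4-methoxybenzaldehyde | COc1c(OCC=C)cc(C=O)cc1Br
F12 | step 3 | 1-(allyloxy)-3-bromo-5-(dimethoxymethyl)-2-methoxybenzene | COc1c(OCC=C)cc(C(OC)OC)cc1Br
F13 | step 3 | 1-(allyloxy)-5-(dimethoxymethyl)-2-methoxy-3-(3-methylbut-2-en-1-yl)benzene | COc1c(OCC=C)cc(C(OC)OC)cc1CC=C(C)C
A1 | alternative 1 | 4-[(2-methylbut-3-yn-2-yl)oxy]-2,6-bis(methoxymethoxy)benzaldehyde | O=Cc1c(OCOC)cc(OC(C)(C)C#C)cc1OCOC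
A2 | alternative 1 | 5,7-bis(methoxymethoxy)-2,2-dimethyl-2H-chromene-6-carbaldehyde | O=Cc1c(OCOC)cc2c(c1OCOC)C=CC(C)(C)O2
A3 | alternative 2 | triisopropyl[(5-methylhex-4-en-1-yn-1-yl)oxy]silane | CC(C)=CCC#CO[Si](C(C)C)(C(C)C)C(C)C
A4 | alternative 2 | 3-ethoxycyclobut-2-en-1-one | CCOC1=CC(=O)C1
A5 | alternative 2 | 5-ethoxy-2-(3-methylbut-2-en-1-yl)-3-[(triisopropylsilyl)oxy]phenol | CCOc1cc(O)c(CC=C(C)C)c(O[Si](C(C)C)(C(C)C)C(C)C)c1
A6 | alternative 3 | 4-formyl-2-(3-hydroxy-3-methylbutyl)-3,5-bis(methoxymethoxy)phenyl trifluoromethanesulfonate | O=Cc1c(OCOC)cc(OS(=O)(=O)C(F)(F)F)c(CCC(C)(C)O)c1OCOC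
A7 | alternative 3 | 5,7-bis(methoxymethoxy)-2,2-dimethylchroman-6-carbaldehyde | O=Cc1c(OCOC)cc2c(c1OCOC)CCC(C)(C)O2
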